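**Strategy**

Guaiane numbering is used. The seven-membered ring (C1, C5–C10) carries its oxygen at C8, the centre of the five-carbon chain C6–C10, and meets the cyclopentenone only along the C1–C5 edge. This maps onto a 1-siloxy-1-propenylcyclopropane (C6–C10, the C7 side chain already on the cyclopropane) and but-3-yn-2-one (C1, C5, C4, C15). A rhodium-catalysed [5+2] cycloaddition forms C5–C6 and C1–C10 in one operation, delivers the C8 oxygen as a silyl enol ether and relays the single catalyst-set stereocentre, C7, to C10. The acetyl group is then grown into the cyclopentenone by a Nazarov-type cationic cyclopentannelation that sets C1, and ketone reduction sets C8.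

Key step: step 4

Remark on numbering: C1 and C5 are the ring-fusion carbons; C2, C3 (carbonyl) and C4 (methyl-bearing) complete the five-membered ring; C6–C10 complete the seven-membered ring; C11 is the carbinol carbon on C7; C14 is the methyl on C10; C15 is the methyl on C4.

The dipeptide in step 3 has to deliver methylene to the enol ether face that leads to 5; the sense of induction is assigned by a test run.

**Route**

Step 1
Reactants: 1 (E)-pent-3-en-2-one; 2 acetone
Product: 3 (E)-6-hydroxy-6-methylhept-2-en-4-one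
Conditions: LiN(i-Pr)2, THF, −78 °C; then 2, −78 °C; AcOH quench
Reagents that add atoms: none
Why: Kinetic deprotonation of the enone at its acetyl methyl group gives the cross-conjugated lithium dienolate, which adds to acetone in a directed aldol addition; no stereocentre is formed.

Step 2
Reactants: 3 (E)-6-hydroxy-6-methylhept-2-en-4-one
Product: 4 (3Z,5E)-2,4-bis[(tert-butyldimethylsilyl)oxy]-2-methylhepta-3,5-diene
Conditions: TBSOTf (2.4 equiv), Et3N, CH2Cl2, −78 → 0 °C
Reagents that add atoms: tert-butyldimethylsilyl triflate, CC(C)(C)[Si](C)(C)OS(=O)(=O)C(F)(F)F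
Why: Silyl triflate/amine soft enolisation converts the ketone into the cross-conjugated 2-siloxydiene and silylates the tertiary alcohol in the same operation; the Z enol ether is expected because the bulky CMe2OTBS group avoids A(1,3) strain with the propenyl group.

Step 3
Reactants: 4 (3Z,5E)-2,4-bis[(tert-butyldimethylsilyl)oxy]-2-methylhepta-3,5-diene
Product: 5 tert-butyl{[(1S,2R)-2-{2-[(tert-butyldimethylsilyl)oxy]propan-2-yl}-1-[(E)-prop-1-en-1-yl]cyclopropyl]oxy}dimethylsilane
Conditions: Et2Zn, CH2I2, N-Boc-Val-Pro-OMe (25 mol %; D,D or L,L enantiomer, chosen to give 5), CH2Cl2, −40 → 0 °C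
Reagents that add atoms: diiodomethane, ICI
Why: Catalytic asymmetric Simmons–Smith cyclopropanation of a silyl enol ether: the electrophilic zinc carbenoid attacks the electron-rich enol ether bond in preference to the propenyl group, syn addition carries the Z geometry into a cis OTBS/side-chain relationship, and the dipeptide-bound carbenoid selects the alkene face and so sets C7 (and C8).

Step 4
Reactants: 5 the vinylcyclopropane; 6 but-3-yn-2-one
Product: 7 1-[(3R,6R)-5-[(tert-butyldimethylsilyl)oxy]-6-{2-[(tert-butyldimethylsilyl)oxy]propan-2-yl}-3-methylcyclohepta-1,4-dien-1-yl]ethan-1-one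
Conditions: [Rh(CO)2Cl]2 (5 mol %), 6 (2 equiv), ClCH2CH2Cl, 60 °C; filtration through Et3N-deactivated silica
Reagents that add atoms: none
Why: [Rh(CO)2Cl]2 (monovalent rhodium) binds the propenyl group of 5 in its s-cis conformer and inserts into the distal cyclopropane bond C8–C6 to give a σ-alkyl/π-allyl rhodacyclohexene (trivalent rhodium); butynone then inserts into the Rh–C10 bond with its unsubstituted terminus, and C(sp2)–C(sp3) reductive elimination joins C5 to C6. The closest known reaction type is the rhodium-catalysed intermolecular [5+2] cycloaddition of 1-siloxy- or 1-alkoxyvinylcyclopropanes with alkynes (homologous Diels–Alder reaction). The seven-membered ring is closed as a metal-templated [5+2] cycloaddition, the second bond arising by reductive elimination from an eight-membered rhodacycle. The only new stereocentre, C10, is set stereospecifically: rhodium bridges C6 and the alkene face anti to C7, so the E geometry of the propenyl group together with the cyclopropane configuration (side chain cis to OTBS, trans to propenyl) places the C10 methyl cis to the C7 side chain, while C7 itself is untouched. The step needs cleavage of C8–C6 and not C8–C7, which the quaternary carbon on C7 secures by blocking the proximal bond, and it needs insertion with the acetyl-bearing alkyne carbon on rhodium, which the methyl group on the allyl terminus and the preference of an acyl-substituted carbon to stay on the metal secure. The C8 oxygen emerges as the silyl enol ether C8=C9, which masks the ketone during the next step.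

Step 5
Reactants: 7 the acetylcycloheptadiene
Product: 10 (1R,7R,10S)-11-[(tert-butyldimethylsilyl)oxy]guai-4-ene-3,8-dione, via tertiary lithium alkoxide 8 (not isolated), via tertiary trifluoroacetate 9 (not isolated)
Conditions: CH2=CHOEt, t-BuLi, THF, −78 → 0 °C; then 7, −78 °C; (CF3CO)2O, 2,6-lutidine, −78 → −20 °C; 1 M HCl, THF, 0 °C → rt
Reagents that add atoms: ethyl vinyl ether, C=COCC; water, O
Why: 1-Ethoxyvinyllithium adds 1,2 to the acetyl group, the trifluoroacetate of the bis-allylic alkoxide ionises to a 2-ethoxypentadienyl cation whose conrotatory 4π-electrocyclisation (Nazarov-type cationic cyclopentannelation) forms C1–C2 on the face of C1 anti to the adjacent C10 methyl group, and aqueous acid then unmasks the C3 enone and the C8 ketone; C1 is the γ-position of the enone, so acid equilibration favours the same trans C2/C14 arrangement.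

Step 6
Reactants: 10 the 3,8-dione
Product: 11 (1R,7S,8R,10S)-11-[(tert-butyldimethylsilyl)oxy]-8-hydroxyguai-4-en-3-one
Conditions: LiBH(s-Bu)3 (1.1 equiv), THF, −78 °C; H2O quench
Reagents that add atoms: none
Why: Substrate-controlled ketone reduction: the bulky hydride attacks the saturated C8 ketone (more electrophilic than the fully substituted cyclopentenone) from the face opposite the adjacent CMe2OTBS group and the C10 methyl group, which gives the C8 alcohol cis to the C7 side chain.

Step 7
Reactants: 11 the C8 alcohol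
Product: 12 (1R,7S,8R,10S)-11-[(tert-butyldimethylsilyl)oxy]-3-oxoguai-4-en-8-yl 2-methylprop-2-enoate
Conditions: methacrylic anhydride, DMAP, Et3N, CH2Cl2, 0 °C → rt
Reagents that add atoms: methacrylic anhydride, C=C(C)C(=O)OC(=O)C(C)=C
Why: DMAP-catalysed acylation of the only free hydroxyl group; no stereocentre is touched.

Step 8
Reactants: 12 the methacrylate silyl ether
Product: 13 (1R,7S,8R,10S)-11-hydroxy-3-oxoguai-4-en-8-yl 2-methylprop-2-enoate
Conditions: HF·pyridine, pyridine, THF, 0 °C → rt
Reagents that add atoms: none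
Why: Fluoride-mediated cleavage of the tertiary silyl ether under buffered, non-basic conditions that leave the methacrylate and the enone untouched.

Step 9
Reactants: 13 the tertiary alcohol
Product: 14 CNP0318307.1, (1R,7S,8R,10S)-11-acetoxy-3-oxoguai-4-en-8-yl 2-methylprop-2-enoate
Conditions: Ac2O, DMAP, Et3N, CH2Cl2, rt → 40 °C
Reagents that add atoms: acetic anhydride, CC(=O)OC(C)=O
Why: DMAP-catalysed acetylation of a tertiary alcohol through the N-acetylpyridinium ion; the C–O bond at C11 is not broken and no stereocentre is affected.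

**Compound list**

1 | (E)-pent-3-en-2-one | C/C=C/C(C)=O | starting material
2 | acetone | CC(C)=O | starting material
3 | (E)-6-hydroxy-6-methylhept-2-en-4-one | C/C=C/C(=O)CC(C)(C)O | intermediate
4 | (3Z,5E)-2,4-bis[(tert-butyldimethylsilyl)oxy]-2-methylhepta-3,5-diene | C/C=C/C(/O[Si](C)(C)C(C)(C)C)=C/C(C)(C)O[Si](C)(C)C(C)(C)C | intermediate
5 | tert-butyl{[(1S,2R)-2-{2-[(tert-butyldimethylsilyl)oxy]propan-2-yl}-1-[(E)-prop-1-en-1-yl]cyclopropyl]oxy}dimethylsilane | C/C=C/[C@@]1(O[Si](C)(C)C(C)(C)C)C[C@@H]1C(C)(C)O[Si](C)(C)C(C)(C)C | intermediate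
6 | but-3-yn-2-one | CC(=O)C#C | starting material
7 | 1-[(3R,6R)-5-[(tert-butyldimethylsilyl)oxy]-6-{2-[(tert-butyldimethylsilyl)oxy]propan-2-yl}-3-methylcyclohepta-1,4-dien-1-yl]ethan-1-one | CC(=O)C1=C[C@@H](C)C=C(O[Si](C)(C)C(C)(C)C)[C@@H](C(C)(C)O[Si](C)(C)C(C)(C)C)C1 | intermediate
8 | lithium 2-[(3R,6R)-5-[(tert-butyldimethylsilyl)oxy]-6-{2-[(tert-butyldimethylsilyl)oxy]propan-2-yl}-3-methylcyclohepta-1,4-dien-1-yl]-3-ethoxybut-3-en-2-olate (both carbinol epimers) | C=C(OCC)C(C)(O[Li])C1=C[C@@H](C)C=C(O[Si](C)(C)C(C)(C)C)[C@@H](C(C)(C)O[Si](C)(C)C(C)(C)C)C1 | intermediate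
9 | 2-[(3R,6R)-5-[(tert-butyldimethylsilyl)oxy]-6-{2-[(tert-butyldimethylsilyl)oxy]propan-2-yl}-3-methylcyclohepta-1,4-dien-1-yl]-3-ethoxybut-3-en-2-yl trifluoroacetate (both carbinol epimers) | C=C(OCC)C(C)(OC(=O)C(F)(F)F)C1=C[C@@H](C)C=C(O[Si](C)(C)C(C)(C)C)[C@@H](C(C)(C)O[Si](C)(C)C(C)(C)C)C1 | intermediate
10 | (1R,7R,10S)-11-[(tert-butyldimethylsilyl)oxy]guai-4-ene-3,8-dione | O=C1C[C@H](C)[C@H]2CC(=O)C(C)=C2C[C@@H]1C(C)(C)O[Si](C)(C)C(C)(C)C | intermediate
11 | (1R,7S,8R,10S)-11-[(tert-butyldimethylsilyl)oxy]-8-hydroxyguai-4-en-3-one | O[C@@H]1C[C@H](C)[C@H]2CC(=O)C(C)=C2C[C@@H]1C(C)(C)O[Si](C)(C)C(C)(C)C | intermediate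
12 | (1R,7S,8R,10S)-11-[(tert-butyldimethylsilyl)oxy]-3-oxoguai-4-en-8-yl 2-methylprop-2-enoate | C=C(C)C(=O)O[C@@H]1C[C@H](C)[C@H]2CC(=O)C(C)=C2C[C@@H]1C(C)(C)O[Si](C)(C)C(C)(C)C | intermediate
13 | (1R,7S,8R,10S)-11-hydroxy-3-oxoguai-4-en-8-yl 2-methylprop-2-enoate | C=C(C)C(=O)O[C@@H]1C[C@H](C)[C@H]2CC(=O)C(C)=C2C[C@@H]1C(C)(C)O | intermediate
14 | CNP0318307.1, (1R,7S,8R,10S)-11-acetoxy-3-oxoguai-4-en-8-yl 2-methylprop-2-enoate | C=C(C)C(=O)O[C@@H]1C[C@H](C)[C@H]2CC(=O)C(C)=C2C[C@@H]1C(C)(C)OC(C)=O | target

**Step count and risks**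

Total step count: 9. Longest linear sequence: 9 steps (1 → 14).

Steps most likely to fail:

1. Step 4. Oxidative addition into the hindered, trisubstituted vinylcyclopropane may be slow, so that rhodium-mediated oligomerisation of the conjugated ynone takes over, and the alkyne may insert with the wrong orientation. The fallback sets out from 5 and comes back at 10. 4-(Trimethylsilyl)but-3-yn-2-one is treated with 1-ethoxyvinyllithium (THF, −78 °C) to give 2-ethoxy-3-methyl-5-(trimethylsilyl)pent-1-en-4-yn-3-ol F1, and K2CO3 in MeOH removes the C-silyl group to give 2-ethoxy-3-methylpent-1-en-4-yn-3-ol F2. This unconjugated propargylic alcohol does not oligomerise as an ynone does, and its quaternary propargylic carbon forces the substituted alkyne carbon away from the methyl-bearing allyl terminus. Cycloaddition with 5 ([Rh(CO)2Cl]2, ClCH2CH2Cl, 60 °C) gives 2-[(3R,6R)-5-[(tert-butyldimethylsilyl)oxy]-6-{2-[(tert-butyldimethylsilyl)oxy]propan-2-yl}-3-methylcyclohepta-1,4-dien-1-yl]-3-ethoxybut-3-en-2-ol F3, the free alcohol of 8. F3 is ionised with (CF3CO)2O/2,6-lutidine and hydrolysed with 1 M HCl as in step 5 to give 10.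

2. Step 5. The enol ether may hydrolyse before the carbinol ionises (acyloin formation), the vinyllithium may deprotonate 7 at C10, or the pentadienyl cation may lose a proton without cyclising. The fallback sets out from 7 and comes back at 10. HC≡CMgBr adds to the acetyl group (THF, 0 °C) and the magnesium alkoxide is trapped with pivaloyl chloride/DMAP to give 2-[(3R,6R)-5-[(tert-butyldimethylsilyl)oxy]-6-{2-[(tert-butyldimethylsilyl)oxy]propan-2-yl}-3-methylcyclohepta-1,4-dien-1-yl]but-3-yn-2-yl pivalate F4. Ph3PAuCl/AgSbF6 (monovalent gold) in wet MeCN then effects the Rautenstrauch rearrangement (1,2-acyloxy shift, cyclisation onto C1, hydrolysis of the dienyl pivalate), and work-up with 1 M HCl cleaves the silyl enol ether to give 10. Because the carbinol centre of F4 is a mixture, C1 epimers are expected; they would be converged by equilibration through the dienolate with DBU.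

3. Step 3. Enantiofacial discrimination by the dipeptide-bound carbenoid may be poor on a non-aryl, trisubstituted dienyl silyl ether, and methylene transfer next to the quaternary carbon may be slow. The fallback sets out from 1 and comes back at 5. TBSOTf/Et3N converts 1 into tert-butyldimethyl{[(3E)-penta-1,3-dien-2-yl]oxy}silane F5. Carbene transfer from tert-butyl diazoacetate with CuOTf (monovalent copper) and 2,2'-isopropylidenebis[(4R)-4-tert-butyl-2-oxazoline] cyclopropanates the terminal enol ether bond, and the isomer with the ester cis to the siloxy group, tert-butyl (1S,2S)-2-[(tert-butyldimethylsilyl)oxy]-2-[(E)-prop-1-en-1-yl]cyclopropane-1-carboxylate F6, is separated. MeMgBr (THF, 0 °C) converts the ester into 2-[(1R,2S)-2-[(tert-butyldimethylsilyl)oxy]-2-[(E)-prop-1-en-1-yl]cyclopropyl]propan-2-ol F7, and TBSOTf/2,6-lutidine gives 5.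

**Further compounds**

F1 | step 4 | 2-ethoxy-3-methyl-5-(trimethylsilyl)pent-1-en-4-yn-3-ol | C=C(OCC)C(C)(O)C#C[Si](C)(C)C
F2 | step 4 | 2-ethoxy-3-methylpent-1-en-4-yn-3-ol | C=C(OCC)C(C)(O)C#C
F3 | step 4 | 2-[(3R,6R)-5-[(tert-butyldimethylsilyl)oxy]-6-{2-[(tert-butyldimethylsilyl)oxy]propan-2-yl}-3-methylcyclohepta-1,4-dien-1-yl]-3-ethoxybut-3-en-2-ol (both carbinol epimers) | C=C(OCC)C(C)(O)C1=C[C@@H](C)C=C(O[Si](C)(C)C(C)(C)C)[C@@H](C(C)(C)O[Si](C)(C)C(C)(C)C)C1
F4 | step 5 | 2-[(3R,6R)-5-[(tert-butyldimethylsilyl)oxy]-6-{2-[(tert-butyldimethylsilyl)oxy]propan-2-yl}-3-methylcyclohepta-1,4-dien-1-yl]but-3-yn-2-yl pivalate (both carbinol epimers) | C#CC(C)(OC(=O)C(C)(C)C)C1=C[C@@H](C)C=C(O[Si](C)(C)C(C)(C)C)[C@@H](C(C)(C)O[Si](C)(C)C(C)(C)C)C1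
F5 | step 3 | tert-butyldimethyl{[(3E)-penta-1,3-dien-2-yl]oxy}silane | C/C=C/C(=C)O[Si](C)(C)C(C)(C)C
F6 | step 3 | tert-butyl (1S,2S)-2-[(tert-butyldimethylsilyl)oxy]-2-[(E)-prop-1-en-1-yl]cyclopropane-1-carboxylate | C/C=C/[C@@]1(O[Si](C)(C)C(C)(C)C)C[C@@H]1C(=O)OC(C)(C)C
F7 | step 3 | 2-[(1R,2S)-2-[(tert-butyldimethylsilyl)oxy]-2-[(E)-prop-1-en-1-yl]cyclopropyl]propan-2-ol | C/C=C/[C@@]1(O[Si](C)(C)C(C)(C)C)C[C@@H]1C(C)(C)O
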